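**Retrosynthetic overview**
1. Haterumaimide N ⇒ C12 aldehyde 28 + cyano imide 32 by a C12–C13 syn-aldol disconnection; the succinimide ring is closed last, with loss of the auxiliary.
2. 28 ⇒ Diels–Alder adduct 17 by C11→C12 homologation and ring-B adjustment (C8–OSi → C8=O → C8=CH2; C7 allylic oxidation, inversion by oxidation/reduction, acetylation).
3. 17 ⇒ trienal 16 by a type 1 intramolecular Diels–Alder reaction that forms C5–C10 and C8–C9 and closes rings A and B in the same step.
4. Feature used: ring B (C5–C6–C7–C8–C9–C10) is fused to ring A along C5–C10, C10 is quaternary and next to C9, and ring-A atoms C1–C4 form a four-atom tether from dienophile carbon C10 to diene carbon C5 that already carries the C2 chloride.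
5. 16 ⇒ (R)-epichlorohydrin (C1–C3), prenyl chloride (C4–C6 and the gem-dimethyl group), acetylide (C9, C10), then methylalumination/chloroformate (C20, C11) and a formylmethylene ylide (C7, C8).

Key step: step 12

Remark: labdane numbering is used for all carbons and β is the face of the C10 methyl group; the prenyl nucleophile is introduced before the acetylide, which requires (R)-epichlorohydrin. The R/S label of the chloride carbon changes among 9–16 only because the CIP ranking of the two chain arms changes; that centre is not touched after step 4.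

**Step 1**
Reactants: 1 (R)-epichlorohydrin; 2 prenyl chloride
Product: 4 (2R)-1-chloro-4,4-dimethylhex-5-en-2-ol, via prenylmagnesium chloride 3 (not isolated)
Conditions: 2, Mg, THF, 0 °C; then 1, THF, −30 → 0 °C (no copper); aq. NH4Cl
Reagents that add atoms: none
Why: Allylic Grignard addition to a terminal epoxide with allylic transposition (SE2′, γ-attack) should join the tertiary prenyl carbon to the epoxide CH2 (C3–C4 bond, quaternary C4 with the C5=C6 vinyl group) without touching the carbinol carbon, which becomes C2.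

**Step 2**
Reactants: 4 (2R)-1-chloro-4,4-dimethylhex-5-en-2-ol
Product: 5 (2R)-2-(2,2-dimethylbut-3-en-1-yl)oxirane
Conditions: powdered NaOH, Et2O, rt
Reagents that add atoms: none
Why: Intramolecular Williamson etherification of the chlorohydrin; the C2–O bond is not broken, so configuration is retained and the electrophilic CH2 is now C1.

**Step 3**
Reactants: 5 (2R)-2-(2,2-dimethylbut-3-en-1-yl)oxirane
Product: 6 (4S)-6,6-dimethyloct-7-en-1-yn-4-ol
Conditions: HC≡CLi·H2NCH2CH2NH2, DMSO, 0 °C → rt
Reagents that add atoms: lithium acetylide–ethylenediamine complex, [Li]C#C.NCCN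
Why: SN2 opening of the terminal epoxide at its CH2 carbon (C1) by acetylide brings in C10 and C9 and leaves the C2 carbinol configuration intact.

**Step 4**
Reactants: 6 (4S)-6,6-dimethyloct-7-en-1-yn-4-ol
Product: 7 (4R)-4-chloro-6,6-dimethyloct-7-en-1-yne
Conditions: PPh3, N-chlorosuccinimide, THF, 0 °C → rt
Reagents that add atoms: N-chlorosuccinimide, O=C1CCC(=O)N1Cl
Why: Appel-type chlorination in which chloride displaces the alkoxyphosphonium group by SN2 with inversion, setting the C2 configuration that becomes the equatorial 2α-chloride.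

**Step 5**
Reactants: 7 (4R)-4-chloro-6,6-dimethyloct-7-en-1-yne
Product: 9 ethyl (2E,5R)-5-chloro-3,7,7-trimethylnona-2,8-dienoate, via alkenyldimethylalane 8 (not isolated)
Conditions: Me3Al, Cp2ZrCl2 (20 mol%), CH2Cl2, 0 °C → rt; then ClCO2Et, 0 °C → rt
Reagents that add atoms: trimethylaluminium, C[Al](C)C; ethyl chloroformate, CCOC(=O)Cl
Why: Zirconium-catalysed syn-methylalumination of the terminal alkyne (Negishi carboalumination) should place methyl on C10 and aluminium on C9, and acylation of the alkenylalane with retention gives the (E)-β-methyl enoate (C11); the hindered vinyl group and the secondary chloride should be inert.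

**Step 6**
Reactants: 9 ethyl (2E,5R)-5-chloro-3,7,7-trimethylnona-2,8-dienoate
Product: 11 ethyl (2E,5S)-5-chloro-9-hydroxy-3,7,7-trimethylnon-2-enoate, via B-alkyl-9-BBN adduct 10 (not isolated)
Conditions: 9-BBN, THF, 0 °C → rt; then H2O2, aq. NaOAc, 0 °C → rt
Reagents that add atoms: hydrogen peroxide, OO
Why: Hydroboration–oxidation with 9-BBN is anti-Markovnikov and selective for the monosubstituted C5=C6 alkene over the electron-poor trisubstituted enoate, and the weakly basic oxidation spares the ester.

**Step 7**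
Reactants: 11 ethyl (2E,5S)-5-chloro-9-hydroxy-3,7,7-trimethylnon-2-enoate
Product: 12 ethyl (2E,5S)-5-chloro-3,7,7-trimethyl-9-oxonon-2-enoate
Conditions: Dess–Martin periodinane, NaHCO3, CH2Cl2, 0 °C → rt
Reagents that add atoms: none
Why: Dess–Martin oxidation under buffered conditions gives the C6 aldehyde without affecting enoate or chloride.

**Step 8**
Reactants: 12 ethyl (2E,5S)-5-chloro-3,7,7-trimethyl-9-oxonon-2-enoate
Product: 13 ethyl (2E,5S,9E)-5-chloro-3,7,7-trimethyl-11-oxoundeca-2,9-dienoate
Conditions: Ph3P=CHCHO, PhMe, 80 °C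
Reagents that add atoms: (triphenylphosphoranylidene)acetaldehyde, O=CC=P(c1ccccc1)(c1ccccc1)c1ccccc1
Why: Wittig olefination with the stabilised formylmethylene ylide adds C7 and C8 and should give the (E)-enal.

**Step 9**
Reactants: 13 ethyl (2E,5S,9E)-5-chloro-3,7,7-trimethyl-11-oxoundeca-2,9-dienoate
Product: 14 ethyl (2E,5R,8E,10E)-11-[(tert-butyldimethylsilyl)oxy]-5-chloro-3,7,7-trimethylundeca-2,8,10-trienoate
Conditions: TBSOTf, Et3N, Et2O, 0 °C → rt
Reagents that add atoms: tert-butyldimethylsilyl triflate, CC(C)(C)[Si](C)(C)OS(=O)(=O)C(F)(F)F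
Why: Silyl dienol ether formation (O-silylation of the enal, then γ-deprotonation at C5) should give the (1E,3E)-1-silyloxydiene, 1E from the s-trans enal and 3E from the bulky quaternary C4; the ester is not enolised under these conditions.

**Step 10**
Reactants: 14 silyl dienol ether ester
Product: 15 (2E,5R,8E,10E)-11-[(tert-butyldimethylsilyl)oxy]-5-chloro-3,7,7-trimethylundeca-2,8,10-trien-1-ol
Conditions: DIBAL-H, CH2Cl2, −78 °C; Rochelle salt
Reagents that add atoms: none
Why: DIBAL-H 1,2-reduction of the enoate gives the allylic alcohol; silyl enol ether and alkyl chloride are inert at low temperature.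

**Step 11**
Reactants: 15 trienol
Product: 16 (2E,5R,8E,10E)-11-[(tert-butyldimethylsilyl)oxy]-5-chloro-3,7,7-trimethylundeca-2,8,10-trienal
Conditions: activated MnO2, CH2Cl2, rt
Reagents that add atoms: none
Why: Allylic oxidation with MnO2 is neutral and selective for the allylic alcohol, so the silyl dienol ether, the base-sensitive δ-chloro enal and the E geometry should survive.

**Step 12**
Reactants: 16 trienal
Product: 17 Diels–Alder adduct, trans-fused Δ6-octalin with 2α-Cl, 8β-OTBS, 9β-CHO, 5α-H and 10β-CH3
Conditions: PhMe (0.01 M), BHT (cat.), base-washed sealed tube, 110 °C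
Reagents that add atoms: none
Why: Thermal, concerted but asynchronous [4+2] cycloaddition in which the electron-rich 1-silyloxydiene C5–C8 (largest HOMO coefficient at C5) adds across the enal C9=C10 (largest LUMO coefficient at the β-carbon C10), so C5–C10 should form ahead of C8–C9; the closest known reaction type is the thermal or Lewis-acid-assisted type 1 intramolecular Diels–Alder reaction of (E,E,E)-1,7,9-decatrienals with a terminal formyl group to trans-decalins. Ring B (C5–C10) is the cyclohexene created by the cycloaddition itself, and ring A (C1–C5, C10) closes at the same time as the tether ring through a chair-like arrangement of C10–C1–C2–C3–C4–C5. C9 and C10 take their relative configuration from the (E)-enal (suprafacial addition keeps the C10 methyl and the formyl group cis), C8 from the (1E)-enol ether combined with the endo position of the formyl group (OTBS cis to CHO), and C5 from the (3E)-alkene in the same endo transition state, which puts H5 anti to the C10 methyl (trans fusion). The absolute sense comes from C2: in the chair-like tether the chloride must be equatorial, because an axial chloride would be syn-diaxial to the axial methyl groups at C4 and C10, and this fixes which diene face meets the dienophile. The step needs endo over exo selectivity and a single diene face; secondary overlap of the formyl group with the diene, the gem-dimethyl group (which also speeds ring closure) and the equatorial preference of C2–Cl should secure them, while the regiochemistry is imposed by the tether and is electronically matched.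

**Step 13**
Reactants: 17 Diels–Alder adduct
Product: 18 9β-(2-methoxyvinyl) enol ether (E/Z mixture)
Conditions: Ph3P(Cl)CH2OMe, KHMDS, THF, −78 → 0 °C
Reagents that add atoms: (methoxymethyl)triphenylphosphonium chloride, COC[P+](c1ccccc1)(c1ccccc1)c1ccccc1.[Cl-]
Why: Wittig methoxymethylenation adds C12 at once, so the β-silyloxy aldehyde is consumed before it can epimerise at C9 or eliminate; C9 stays equatorial (β).

**Step 14**
Reactants: 18 enol ether
Product: 19 9β-(1,3-dioxolan-2-ylmethyl) compound
Conditions: HOCH2CH2OH, PPTS (10 mol%), CH2Cl2, rt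
Reagents that add atoms: ethylene glycol, OCCO
Why: Acid-catalysed addition of the diol to the enol ether and transacetalisation (loss of methanol) gives the dioxolane that masks the C12 aldehyde; PPTS is too mild to cleave the hindered secondary TBS ether.

**Step 15**
Reactants: 19 dioxolane
Product: 20 saturated decalin (C6–C7 reduced)
Conditions: H2 (3 atm), 5% Pt/C, EtOAc, rt
Reagents that add atoms: none
Why: Heterogeneous catalytic hydrogenation saturates the cis-disubstituted C6=C7 alkene; platinum is chosen to avoid hydrogenolysis of the allylic C–O and the C–Cl bonds, and no stereocentre is created.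

**Step 16**
Reactants: 20 silyl ether
Product: 21 8β-alcohol
Conditions: TBAF, THF, rt → 50 °C
Reagents that add atoms: none
Why: Fluoride-mediated desilylation frees the axial C8 alcohol; acetal and chloride are inert.

**Step 17**
Reactants: 21 8β-alcohol
Product: 22 C8 ketone
Conditions: Dess–Martin periodinane, NaHCO3, CH2Cl2, rt
Reagents that add atoms: none
Why: Dess–Martin oxidation of the hindered axial alcohol gives the C8 ketone; the equatorial C9 side chain is the thermodynamic epimer.

**Step 18**
Reactants: 22 C8 ketone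
Product: 23 8(17)-alkene
Conditions: Ph3PCH3Br, KOt-Bu, PhMe, 80 °C
Reagents that add atoms: methyltriphenylphosphonium bromide, C[P+](c1ccccc1)(c1ccccc1)c1ccccc1.[Br-]
Why: Wittig methylenation of the hindered ketone installs C17; reversible enolisation is harmless because the equatorial C9 substituent is the stable epimer, and the equatorial chloride has no anti-periplanar hydrogen for E2.

**Step 19**
Reactants: 23 8(17)-alkene
Product: 24 7α-alcohol
Conditions: SeO2 (0.3 equiv), t-BuOOH (anhydrous, 3 equiv), CH2Cl2, 0 °C → rt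
Reagents that add atoms: selenium dioxide, O=[Se]=O; tert-butyl hydroperoxide, CC(C)(C)OO
Why: Catalytic selenium dioxide allylic oxidation (ene reaction at C17 with removal of the axial 7α-H, then [2,3]-sigmatropic shift) should restore the exocyclic alkene and deliver oxygen to C7 from the α face, giving the axial alcohol.

**Step 20**
Reactants: 24 7α-alcohol
Product: 25 8(17)-en-7-one
Conditions: Dess–Martin periodinane, NaHCO3, CH2Cl2, 0 °C
Reagents that add atoms: none
Why: Dess–Martin oxidation gives the exo-methylene ketone; buffering and low temperature are meant to prevent migration of the alkene into the ring.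

**Step 21**
Reactants: 25 8(17)-en-7-one
Product: 26 7β-alcohol
Conditions: NaBH4, CeCl3·7H2O, MeOH, −78 → −40 °C
Reagents that add atoms: none
Why: Luche 1,2-reduction in which hydride should add axially from the α face of the C7 ketone, giving the equatorial 7β-alcohol and so correcting C7.

**Step 22**
Reactants: 26 7β-alcohol
Product: 27 7β-acetate
Conditions: Ac2O, pyridine, DMAP (cat.), CH2Cl2, rt
Reagents that add atoms: acetic anhydride, CC(=O)OC(C)=O
Why: DMAP-catalysed acylation of the equatorial allylic alcohol proceeds with retention at C7.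

**Step 23**
Reactants: 27 7β-acetate dioxolane
Product: 28 C12 aldehyde (7β-acetoxy-2α-chloro-8(17)-ene)
Conditions: PPTS, acetone/H2O (10:1), 50 °C
Reagents that add atoms: water, O
Why: Mild acid-catalysed acetal hydrolysis unmasks the C12 aldehyde under conditions too weak to ionise the allylic acetate or isomerise the exocyclic alkene.

**Step 24**
Reactants: 29 (R)-4-benzyl-2-oxazolidinone; 30 3-cyanopropanoic acid
Product: 32 (R)-4-benzyl-3-(3-cyanopropanoyl)oxazolidin-2-one, via mixed pivalic anhydride 31 (not isolated)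
Conditions: 30, PivCl, Et3N, THF, −20 °C; then 29, LiCl, rt
Reagents that add atoms: none
Why: N-Acylation of the oxazolidinone through the mixed pivalic anhydride, which is attacked at its less hindered carbonyl.

**Step 25**
Reactants: 28 C12 aldehyde; 32 cyano imide
Product: 34 syn-aldol adduct (12S,13R), via dibutylboron Z-enolate 33 (not isolated)
Conditions: 32, n-Bu2BOTf, i-Pr2NEt, CH2Cl2, −78 → 0 °C; then 28, −78 → 0 °C; pH 7 buffer, MeOH, H2O2
Reagents that add atoms: none
Why: Evans syn-aldol reaction in which the (Z)-boron enolate reacts through a chair-like Zimmerman–Traxler transition state on the face opposite the benzyl group, so the (R)-auxiliary should set 12S and 13R while forming the C12–C13 bond.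

**Step 26**
Reactants: 34 nitrile aldol adduct
Product: 35 primary amide
Conditions: [PtH(PMe2OH)(PMe2O)2H] (5 mol%), EtOH/H2O (4:1), 70 °C
Reagents that add atoms: water, O
Why: Platinum-catalysed nitrile hydration under neutral conditions stops at the primary amide and tolerates acetate, imide, alkene and alkyl chloride.

**Step 27**
Reactants: 35 primary amide
Product: 36 haterumaimide N
Conditions: DBU (1 equiv), THF, 0 °C → rt; then AcOH
Reagents that add atoms: none
Why: Base-promoted intramolecular N-acylation (5-exo-trig, aspartimide-type closure) in which the amide nitrogen attacks the activated exocyclic imide carbonyl C16 and expels the oxazolidinone, closing the succinimide without touching C12 or C13.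

**Compound list**
1 | (R)-epichlorohydrin | ClC[C@H]1CO1 | starting material
2 | prenyl chloride (1-chloro-3-methylbut-2-ene) | CC(C)=CCCl | starting material
3 | prenylmagnesium chloride | CC(C)=CC[Mg]Cl | intermediate
4 | (2R)-1-chloro-4,4-dimethylhex-5-en-2-ol | C=CC(C)(C)C[C@@H](O)CCl | intermediate
5 | (2R)-2-(2,2-dimethylbut-3-en-1-yl)oxirane | C=CC(C)(C)C[C@@H]1CO1 | intermediate
6 | (4S)-6,6-dimethyloct-7-en-1-yn-4-ol | C#CC[C@H](O)CC(C)(C)C=C | intermediate
7 | (4R)-4-chloro-6,6-dimethyloct-7-en-1-yne | C#CC[C@@H](Cl)CC(C)(C)C=C | intermediate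
8 | (E)-alkenyldimethylalane from syn-methylalumination of 7 (chloride carbon as in 7) | C[Al](C)/C=C(C)/C[C@@H](Cl)CC(C)(C)C=C | intermediate
9 | ethyl (2E,5R)-5-chloro-3,7,7-trimethylnona-2,8-dienoate | CCOC(=O)/C=C(C)/C[C@@H](Cl)CC(C)(C)C=C | intermediate
10 | ethyl (2E,5S)-9-(9-borabicyclo[3.3.1]nonan-9-yl)-5-chloro-3,7,7-trimethylnon-2-enoate | CCOC(=O)/C=C(C)/C[C@@H](Cl)CC(C)(C)CCB1C2CCCC1CCC2 | intermediate
11 | ethyl (2E,5S)-5-chloro-9-hydroxy-3,7,7-trimethylnon-2-enoate | CCOC(=O)/C=C(C)/C[C@@H](Cl)CC(C)(C)CCO | intermediate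
12 | ethyl (2E,5S)-5-chloro-3,7,7-trimethyl-9-oxonon-2-enoate | CCOC(=O)/C=C(C)/C[C@@H](Cl)CC(C)(C)CC=O | intermediate
13 | ethyl (2E,5S,9E)-5-chloro-3,7,7-trimethyl-11-oxoundeca-2,9-dienoate | CCOC(=O)/C=C(C)/C[C@@H](Cl)CC(C)(C)C/C=C/C=O | intermediate
14 | ethyl (2E,5R,8E,10E)-11-[(tert-butyldimethylsilyl)oxy]-5-chloro-3,7,7-trimethylundeca-2,8,10-trienoate | CCOC(=O)/C=C(C)/C[C@@H](Cl)CC(C)(C)/C=C/C=C/O[Si](C)(C)C(C)(C)C | intermediate
15 | (2E,5R,8E,10E)-11-[(tert-butyldimethylsilyl)oxy]-5-chloro-3,7,7-trimethylundeca-2,8,10-trien-1-ol | OC/C=C(C)/C[C@@H](Cl)CC(C)(C)/C=C/C=C/O[Si](C)(C)C(C)(C)C | intermediate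
16 | (2E,5R,8E,10E)-11-[(tert-butyldimethylsilyl)oxy]-5-chloro-3,7,7-trimethylundeca-2,8,10-trienal | O=C/C=C(C)/C[C@@H](Cl)CC(C)(C)/C=C/C=C/O[Si](C)(C)C(C)(C)C | intermediate
17 | trans-fused Δ6-octalin 9β-carbaldehyde with 2α-Cl, 8β-OTBS, 4,4,10β-trimethyl, 5α-H | CC(C)(C)[Si](C)(C)O[C@H]1C=C[C@H]2C(C)(C)C[C@H](Cl)C[C@]2(C)[C@H]1C=O | intermediate
18 | 9β-(2-methoxyvinyl) analogue of 17 (E/Z mixture) | CC(C)(C)[Si](C)(C)O[C@H]1C=C[C@H]2C(C)(C)C[C@H](Cl)C[C@]2(C)[C@H]1C=COC | intermediate
19 | 9β-(1,3-dioxolan-2-ylmethyl)-2α-chloro-8β-OTBS-Δ6-octalin | CC(C)(C)[Si](C)(C)O[C@H]1C=C[C@H]2C(C)(C)C[C@H](Cl)C[C@]2(C)[C@H]1CC3OCCO3 | intermediate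
20 | 9β-(1,3-dioxolan-2-ylmethyl)-2α-chloro-8β-OTBS trans-decalin | CC(C)(C)[Si](C)(C)O[C@H]1CC[C@H]2C(C)(C)C[C@H](Cl)C[C@]2(C)[C@H]1CC3OCCO3 | intermediate
21 | 9β-(1,3-dioxolan-2-ylmethyl)-2α-chloro trans-decalin-8β-ol | O[C@H]1CC[C@H]2C(C)(C)C[C@H](Cl)C[C@]2(C)[C@H]1CC3OCCO3 | intermediate
22 | 9β-(1,3-dioxolan-2-ylmethyl)-2α-chloro trans-decalin-8-one | O=C1CC[C@H]2C(C)(C)C[C@H](Cl)C[C@]2(C)[C@H]1CC3OCCO3 | intermediate
23 | 2α-chloro-8(17)-ene with C12 dioxolane | C=C1CC[C@H]2C(C)(C)C[C@H](Cl)C[C@]2(C)[C@H]1CC3OCCO3 | intermediate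
24 | 2α-chloro-8(17)-en-7α-ol with C12 dioxolane | C=C1[C@H](O)C[C@H]2C(C)(C)C[C@H](Cl)C[C@]2(C)[C@H]1CC3OCCO3 | intermediate
25 | 2α-chloro-8(17)-en-7-one with C12 dioxolane | C=C1C(=O)C[C@H]2C(C)(C)C[C@H](Cl)C[C@]2(C)[C@H]1CC3OCCO3 | intermediate
26 | 2α-chloro-8(17)-en-7β-ol with C12 dioxolane | C=C1[C@@H](O)C[C@H]2C(C)(C)C[C@H](Cl)C[C@]2(C)[C@H]1CC3OCCO3 | intermediate
27 | 7β-acetoxy-2α-chloro-8(17)-ene with C12 dioxolane | C=C1[C@@H](OC(C)=O)C[C@H]2C(C)(C)C[C@H](Cl)C[C@]2(C)[C@H]1CC3OCCO3 | intermediate
28 | 7β-acetoxy-2α-chloro-8(17)-en-12-al (13,14,15,16-tetranorlabdane aldehyde) | C=C1[C@@H](OC(C)=O)C[C@H]2C(C)(C)C[C@H](Cl)C[C@]2(C)[C@H]1CC=O | intermediate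
29 | (R)-4-benzyl-2-oxazolidinone | O=C1N[C@H](Cc2ccccc2)CO1 | starting material
30 | 3-cyanopropanoic acid | N#CCCC(=O)O | starting material
31 | 3-cyanopropanoic pivalic anhydride | N#CCCC(=O)OC(=O)C(C)(C)C | intermediate
32 | (R)-4-benzyl-3-(3-cyanopropanoyl)oxazolidin-2-one | N#CCCC(=O)N1[C@H](Cc2ccccc2)COC1=O | intermediate
33 | dibutylboron (Z)-enolate of 32 | N#CC/C=C(\OB(CCCC)CCCC)N1[C@H](Cc2ccccc2)COC1=O | intermediate
34 | (R)-4-benzyl-3-[(2R,3S)-2-(cyanomethyl)-3-hydroxy-4-(decalin-9β-yl)butanoyl]oxazolidin-2-one (decalin as in 28) | C=C1[C@@H](OC(C)=O)C[C@H]2C(C)(C)C[C@H](Cl)C[C@]2(C)[C@H]1C[C@H](O)[C@@H](CC#N)C(=O)N1[C@H](Cc3ccccc3)COC1=O | intermediate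
35 | primary amide from hydration of the nitrile of 34 | C=C1[C@@H](OC(C)=O)C[C@H]2C(C)(C)C[C@H](Cl)C[C@]2(C)[C@H]1C[C@H](O)[C@@H](CC(N)=O)C(=O)N1[C@H](Cc3ccccc3)COC1=O | intermediate
36 | haterumaimide N | C=C1[C@@H](OC(C)=O)C[C@H]2C(C)(C)C[C@H](Cl)C[C@]2(C)[C@H]1C[C@H](O)[C@H]1CC(=O)NC1=O | target

**Step count**
Total: 27 steps. Longest linear sequence: 26 steps (steps 1–23 and 25–27).

**Steps most likely to fail**

Step 12 (intramolecular Diels–Alder). The β,β-disubstituted enal is a slow dienophile and the bond C5–C10 is congested, so the trienal may be lost to intermolecular Mukaiyama-type condensation, enal isomerisation or vinylogous loss of HCl before it cyclises; the endo preference that gives the trans fusion may also erode at the temperature needed. Any (1Z)-dienol ether carried from step 9 should not cyclise and would be removed here. Fallback: run the cycloaddition on the more robust ester. Setting out from 14, heating (o-dichlorobenzene, BHT, 180 °C) should give the trans-fused ethyl ester adduct F1; ring-fusion isomers would be separated at this stage. DIBAL-H reduction (CH2Cl2, −78 °C) gives the C11 primary alcohol F2, and Dess–Martin oxidation with pyridine returns to the route at 17.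

Step 13 (methoxymethylenation). The C9–H is anti-periplanar to the axial C8–OTBS group, so the basic ylide may cause β-elimination of silanolate or epimerisation, and addition to the neopentyl-type aldehyde may be slow. Fallback: homologate by non-basic methylenation and hydroboration. Setting out from 17, Tebbe methylenation (THF, pyridine, −40 → 0 °C) gives the 9β-vinyl compound F3. 9-BBN reacts selectively at the terminal alkene to give the B-alkyl-9-BBN adduct F4 (not isolated), which H2O2/aq. NaOAc oxidises to the C12 primary alcohol F5. Dess–Martin oxidation gives the C12 aldehyde F6, and acetalisation (ethylene glycol, PPTS, benzene, Dean–Stark) returns to the route at 19.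

Step 19 (selenium dioxide oxidation). The ene reaction may take the tertiary allylic C9–H instead of the C7–H, the alcohol may over-oxidise, or selenious acid may cleave the acetal. Fallback: oxidise C7 through the ketone enolate before methylenation. Setting out from 22, kinetic deprotonation at the C7 methylene (LDA, Et3SiCl, THF, −78 °C) gives the Δ7 triethylsilyl enol ether F7. Rubottom oxidation (dimethyldioxirane, acetone, −40 °C → rt; attack anti to the C10 methyl, then silyl migration) gives the 7α-(triethylsilyloxy) ketone F8. Wittig methylenation (Ph3PCH3Br, KOt-Bu, PhMe) gives the 7α-silyloxy 8(17)-alkene F9, and TBAF returns to the route at 24. Should the oxidation give the 7β epimer instead, the same sequence would end at 26 and steps 20 and 21 would be omitted.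

**Further compounds**
F1 | step 12 | ethyl ester analogue of 17 (CO2Et at C9β, 2α-Cl, 8β-OTBS, Δ6) | CC(C)(C)[Si](C)(C)O[C@H]1C=C[C@H]2C(C)(C)C[C@H](Cl)C[C@]2(C)[C@H]1C(=O)OCC
F2 | step 12 | C11 primary alcohol (9β-CH2OH, 2α-Cl, 8β-OTBS, Δ6) | CC(C)(C)[Si](C)(C)O[C@H]1C=C[C@H]2C(C)(C)C[C@H](Cl)C[C@]2(C)[C@H]1CO
F3 | step 13 | 9β-vinyl compound (2α-Cl, 8β-OTBS, Δ6) | CC(C)(C)[Si](C)(C)O[C@H]1C=C[C@H]2C(C)(C)C[C@H](Cl)C[C@]2(C)[C@H]1C=C
F4 | step 13 | B-alkyl-9-BBN adduct at C12 | CC(C)(C)[Si](C)(C)O[C@H]1C=C[C@H]2C(C)(C)C[C@H](Cl)C[C@]2(C)[C@H]1CCB3C4CCCC3CCC4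
F5 | step 13 | C12 primary alcohol (2α-Cl, 8β-OTBS, Δ6) | CC(C)(C)[Si](C)(C)O[C@H]1C=C[C@H]2C(C)(C)C[C@H](Cl)C[C@]2(C)[C@H]1CCO
F6 | step 13 | C12 aldehyde (2α-Cl, 8β-OTBS, Δ6) | CC(C)(C)[Si](C)(C)O[C@H]1C=C[C@H]2C(C)(C)C[C@H](Cl)C[C@]2(C)[C@H]1CC=O
F7 | step 19 | Δ7 triethylsilyl enol ether of 22 | CC[Si](CC)(CC)OC1=CC[C@H]2C(C)(C)C[C@H](Cl)C[C@]2(C)[C@H]1CC3OCCO3
F8 | step 19 | 7α-(triethylsilyloxy)-8-ketone with C12 dioxolane | O=C1[C@H](O[Si](CC)(CC)CC)C[C@H]2C(C)(C)C[C@H](Cl)C[C@]2(C)[C@H]1CC3OCCO3
F9 | step 19 | 7α-(triethylsilyloxy)-8(17)-alkene with C12 dioxolane | C=C1[C@H](O[Si](CC)(CC)CC)C[C@H]2C(C)(C)C[C@H](Cl)C[C@]2(C)[C@H]1CC3OCCO3
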